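**Retrosynthetic overview**
- Pakyonol comes from an O-benzyl macrocycle with one C=C between rings A and D; a single hydrogenation reduces the C=C and removes the benzyl group.
- That macrocycle comes from an open-chain 3-aryloxy-2-pyrone carrying a sulfonyl diene: intramolecular Diels–Alder, loss of CO2 and loss of sulfinic acid build ring D and the 20-membered ring in one operation.
- The open chain comes from an sp3–sp2 Suzuki coupling of a ring C styrene (pyrone ether) with a ring A–B aryl bromide (sulfonyl diene).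
- Ring C piece: 3-hydroxy-2-pyrone + 3-(benzyloxy)-4-fluorobenzaldehyde (SNAr, then methylenation). Ring A–B piece: isovanillin + 4-bromophenylboronic acid (Chan–Lam, then two olefinations).
- Ring order: rings A, B and C are bought as benzenes; ring D and the macrocycle form last and together.

Assumption: the SMILES has no stereodescriptor and pakyonol has no configurationally stable stereo-element, so the achiral compound itself is the target and no asymmetric step is needed.

**Route**

Step 1
Reactants: 1 isovanillin; 2 (4-bromophenyl)boronic acid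
Product: 3 3-(4-bromophenoxy)-4-methoxybenzaldehyde
Conditions: Cu(OAc)2 (0.2 equiv), pyridine (3 equiv), 4 Å molecular sieves, CH2Cl2, O2 (1 atm), rt, 36 h
Reagents that add atoms: none
Why: Chan–Lam–Evans oxidative C–O coupling joins the phenol oxygen to the boron-bearing carbon under mild aerobic copper catalysis and leaves the aldehyde and the aryl bromide untouched.

Step 2
Reactants: 3 3-(4-bromophenoxy)-4-methoxybenzaldehyde
Product: 5 2-(4-bromophenoxy)-1-methoxy-4-[(1E,3E)-4-(phenylsulfonyl)buta-1,3-dien-1-yl]benzene, via enal 4 (not isolated)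
Conditions: Ph3P=CHCHO (1.1 equiv), toluene, 80 °C; then added to (EtO)2P(O)CH2SO2Ph/NaH, THF, 0 °C to rt
Reagents that add atoms: (triphenylphosphoranylidene)acetaldehyde, O=CC=P(c1ccccc1)(c1ccccc1)c1ccccc1; diethyl [(phenylsulfonyl)methyl]phosphonate, CCOP(=O)(CS(=O)(=O)c1ccccc1)OCC
Why: a Wittig reaction with the stabilised formyl ylide gives the (E)-enal and a Horner–Wadsworth–Emmons olefination with the sulfonyl phosphonate anion then gives the (E,E)-sulfonyl diene, both E-selective because the carbanions are stabilised.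

Step 3
Reactants: 6 3-hydroxy-2H-pyran-2-one; 7 3-(benzyloxy)-4-fluorobenzaldehyde
Product: 8 3-(benzyloxy)-4-[(2-oxo-2H-pyran-3-yl)oxy]benzaldehyde
Conditions: K2CO3 (1.5 equiv), DMSO, 4 Å molecular sieves, 100 °C
Reagents that add atoms: none
Why: nucleophilic aromatic substitution (SNAr), in which the deprotonated acidic enol oxygen of the pyrone displaces the fluoride activated by the para aldehyde through a Meisenheimer complex.

Step 4
Reactants: 8 3-(benzyloxy)-4-[(2-oxo-2H-pyran-3-yl)oxy]benzaldehyde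
Product: 9 3-[2-(benzyloxy)-4-ethenylphenoxy]-2H-pyran-2-one
Conditions: Ph3PCH3Br (1.2 equiv), KOtBu (1.15 equiv), THF, −78 to 0 °C
Reagents that add atoms: methyltriphenylphosphonium bromide, C[P+](c1ccccc1)(c1ccccc1)c1ccccc1.[Br-]
Why: Wittig methylenation with the non-stabilised ylide at low temperature is far faster at the aldehyde than any attack on the pyrone lactone.

Step 5
Reactants: 9 3-[2-(benzyloxy)-4-ethenylphenoxy]-2H-pyran-2-one; 5 2-(4-bromophenoxy)-1-methoxy-4-[(1E,3E)-4-(phenylsulfonyl)buta-1,3-dien-1-yl]benzene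
Product: 11 3-[2-(benzyloxy)-4-[2-[4-[2-methoxy-5-[(1E,3E)-4-(phenylsulfonyl)buta-1,3-dien-1-yl]phenoxy]phenyl]ethyl]phenoxy]-2H-pyran-2-one, via alkylborane 10 (not isolated)
Conditions: 9 (1.2 equiv), 9-BBN (1.15 equiv), THF, 0 °C to rt; then aq. Cs2CO3, 5 (1.0 equiv), Pd(dppf)Cl2 (5 mol %), AsPh3 (10 mol %), DMF/THF/H2O, rt to 45 °C
Reagents that add atoms: 9-borabicyclo[3.3.1]nonane (9-BBN), B1C2CCCC1CCC2 (its boron unit is carried only in intermediate 10; product 11 keeps one hydrogen from it)
Why: anti-Markovnikov hydroboration of the terminal styrene followed by sp3–sp2 Suzuki–Miyaura coupling with the aryl bromide forms the saturated two-carbon bridge directly, so no hydrogenation is needed while the pyrone and the vinyl sulfone are present.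

Step 6
Reactants: 11 3-[2-(benzyloxy)-4-[2-[4-[2-methoxy-5-[(1E,3E)-4-(phenylsulfonyl)buta-1,3-dien-1-yl]phenoxy]phenyl]ethyl]phenoxy]-2H-pyran-2-one
Product: 14 O-benzyl didehydropakyonol (macrocyclic E-stilbene), via bridged lactone 12 (not isolated), via cyclohexadiene 13 (not isolated)
Conditions: 1,2-dichlorobenzene (0.001 M), BHT (0.1 equiv), 200 °C, sealed vessel, 24–36 h; then DBU (2 equiv), 60 °C
Reagents that add atoms: none
Why: intramolecular normal-electron-demand pyrone Diels–Alder reaction in which the electron-rich C6 terminus of the 3-aryloxypyrone bonds to the β-carbon of the vinyl sulfone, followed by retro-Diels–Alder loss of CO2 and base-assisted elimination of benzenesulfinic acid, aromatises the new ring with the bridge meta to the ether oxygen, so ring D and the 20-membered macrocycle close in one operation while high dilution suppresses oligomers and all transient stereocentres are erased.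

Step 7
Reactants: 14 O-benzyl didehydropakyonol (macrocyclic E-stilbene)
Product: 15 pakyonol
Conditions: H2 (1 atm), Pd/C (10 wt %), EtOAc/EtOH 1:1, rt
Reagents that add atoms: none
Why: heterogeneous catalytic hydrogenation reduces the stilbene C=C and hydrogenolyses the benzyl ether in one pot, while the aryl methyl ether and the diaryl ethers are inert and no stereocentre is created.

**Compound list**

1 | isovanillin (3-hydroxy-4-methoxybenzaldehyde) | COc1ccc(C=O)cc1O | starting material
2 | (4-bromophenyl)boronic acid | OB(O)c1ccc(Br)cc1 | starting material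
3 | 3-(4-bromophenoxy)-4-methoxybenzaldehyde | COc1ccc(C=O)cc1Oc1ccc(Br)cc1 | intermediate
4 | (2E)-3-[3-(4-bromophenoxy)-4-methoxyphenyl]prop-2-enal (enal) | COc1ccc(/C=C/C=O)cc1Oc1ccc(Br)cc1 | intermediate
5 | 2-(4-bromophenoxy)-1-methoxy-4-[(1E,3E)-4-(phenylsulfonyl)buta-1,3-dien-1-yl]benzene | COc1ccc(/C=C/C=C/S(=O)(=O)c2ccccc2)cc1Oc1ccc(Br)cc1 | intermediate
6 | 3-hydroxy-2H-pyran-2-one (catalogue compound; also one step from mucic acid) | O=C1OC=CC=C1O | starting material
7 | 3-(benzyloxy)-4-fluorobenzaldehyde (catalogue building block) | O=Cc1ccc(F)c(OCc2ccccc2)c1 | starting material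
8 | 3-(benzyloxy)-4-[(2-oxo-2H-pyran-3-yl)oxy]benzaldehyde | O=Cc1ccc(OC2=CC=COC2=O)c(OCc2ccccc2)c1 | intermediate
9 | 3-[2-(benzyloxy)-4-ethenylphenoxy]-2H-pyran-2-one | C=Cc1ccc(OC2=CC=COC2=O)c(OCc2ccccc2)c1 | intermediate
10 | alkylborane: 3-[2-(benzyloxy)-4-[2-(9-borabicyclo[3.3.1]nonan-9-yl)ethyl]phenoxy]-2H-pyran-2-one | O=C1OC=CC=C1Oc1ccc(CCB2C3CCCC2CCC3)cc1OCc1ccccc1 | intermediate
11 | open-chain pyrone/sulfonyl diene: 3-[2-(benzyloxy)-4-[2-[4-[2-methoxy-5-[(1E,3E)-4-(phenylsulfonyl)buta-1,3-dien-1-yl]phenoxy]phenyl]ethyl]phenoxy]-2H-pyran-2-one | COc1ccc(/C=C/C=C/S(=O)(=O)c2ccccc2)cc1Oc1ccc(CCc2ccc(OC3=CC=COC3=O)c(OCc3ccccc3)c2)cc1 | intermediate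
12 | bridged lactone cycloadduct (macrocyclic 2-oxabicyclo[2.2.2]oct-5-en-3-one carrying the phenylsulfonyl group; endo/exo mixture, racemic, ring stereocentres therefore left open) | COc1ccc(/C=C/C2C3C=CC(Oc4ccc(CCc5ccc(O6)cc5)cc4OCc4ccccc4)(C(=O)O3)C2S(=O)(=O)c2ccccc2)cc16 | intermediate
13 | cyclohexadiene after CO2 loss (sulfonyl and bridge carbon trans, racemic; one enantiomer drawn) | COc1ccc(/C=C/[C@@H]2C=CC=C(Oc3ccc(CCc4ccc(O5)cc4)cc3OCc3ccccc3)[C@H]2S(=O)(=O)c2ccccc2)cc15 | intermediate
14 | O-benzyl didehydropakyonol (macrocycle with E C=C between rings A and D, ring C as benzyl ether) | COc1ccc(/C=C/c2cccc(Oc3ccc(CCc4ccc(O5)cc4)cc3OCc3ccccc3)c2)cc15 | intermediate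
15 | pakyonol | COc1ccc2cc1Oc1ccc(cc1)CCc1ccc(c(O)c1)Oc1cccc(c1)CC2 | target

**Step count and risks**

Total: 7 steps (steps 2 and 5 are one-pot, two-stage operations). Longest linear sequence: 5 steps (1 → 2 → 5 → 6 → 7, or 3 → 4 → 5 → 6 → 7).

Most likely to fail:

Step 6 (macrocyclising Diels–Alder). A β-substituted vinyl sulfone is only a moderate dienophile and the ring is 20-membered, so oligomers or recovered 11 are possible. The fallback sets out from 5 and 6 and comes back at 14. The cycloaddition is run between two molecules and the large ring is closed afterwards by C–C coupling. Compounds 6 and 5 with Et3N in toluene at rt give the bridged hydroxy lactone F1. Heating to 120 °C with DBU expels CO2 to give the cyclohexadienol F2 (not isolated) and then benzenesulfinic acid to give the phenol F3. SNAr of the phenol on 7 (K2CO3, DMF, 110 °C) gives the diaryl ether aldehyde F4, and Wittig methylenation gives the styrene F5. 9-BBN adds only to the terminal alkene to give the alkylborane F6 (not isolated). This closes onto the aryl bromide by intramolecular Suzuki coupling under high dilution (Pd(dppf)Cl2, AsPh3, Cs2CO3, DMF/THF/H2O, slow addition) to give 14.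

Step 3 (SNAr with the pyrone enolate). The pyronate is a weak nucleophile and may not survive hot carbonate. The fallback sets out from 7 and comes back at 8, and it inverts the polarity of the ether coupling. The activated fluoride of 7 is hydrolysed (KOH, DMSO/H2O, 80 °C) to 3-(benzyloxy)-4-hydroxybenzaldehyde F7. This phenol is then joined to 3-bromo-2H-pyran-2-one by an Ullmann-type vinylic C–O coupling (CuI, N,N-dimethylglycine, Cs2CO3, dioxane, 90 °C) to give 8.

Step 5 (hydroboration–Suzuki union). The sulfonyl diene may suffer Heck-type insertion, conjugate addition of the base or reduction by residual borane. The fallback sets out from 10 and 3 and comes back at 11, and it moves the cross-coupling in front of the diene construction. Alkylborane 10 is coupled with bromo aldehyde 3 under the same palladium catalysis to give the bibenzyl aldehyde F8. The Wittig reaction with Ph3P=CHCHO then gives the enal F9, and the Horner–Wadsworth–Emmons olefination with the sulfonyl phosphonate gives 11.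

**Further compounds**

F1 | step 6 | bridged hydroxy lactone from 5 and 6 (endo/exo mixture, racemic) | COc1ccc(/C=C/C2C3C=CC(O)(C(=O)O3)C2S(=O)(=O)c2ccccc2)cc1Oc1ccc(Br)cc1
F2 | step 6 | cyclohexadienol after CO2 loss (trans, racemic; one enantiomer drawn) | COc1ccc(/C=C/[C@@H]2C=CC=C(O)[C@H]2S(=O)(=O)c2ccccc2)cc1Oc1ccc(Br)cc1
F3 | step 6 | 3-[(E)-2-[3-(4-bromophenoxy)-4-methoxyphenyl]ethenyl]phenol | COc1ccc(/C=C/c2cccc(O)c2)cc1Oc1ccc(Br)cc1
F4 | step 6 | 3-(benzyloxy)-4-[3-[(E)-2-[3-(4-bromophenoxy)-4-methoxyphenyl]ethenyl]phenoxy]benzaldehyde | COc1ccc(/C=C/c2cccc(Oc3ccc(C=O)cc3OCc3ccccc3)c2)cc1Oc1ccc(Br)cc1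
F5 | step 6 | 2-(benzyloxy)-4-ethenyl-1-[3-[(E)-2-[3-(4-bromophenoxy)-4-methoxyphenyl]ethenyl]phenoxy]benzene | COc1ccc(/C=C/c2cccc(Oc3ccc(C=C)cc3OCc3ccccc3)c2)cc1Oc1ccc(Br)cc1
F6 | step 6 | B-alkyl-9-BBN derived from F5 | COc1ccc(/C=C/c2cccc(Oc3ccc(CCB4C5CCCC4CCC5)cc3OCc3ccccc3)c2)cc1Oc1ccc(Br)cc1
F7 | step 3 | 3-(benzyloxy)-4-hydroxybenzaldehyde | O=Cc1ccc(O)c(OCc2ccccc2)c1
F8 | step 5 | 3-[4-[2-[3-(benzyloxy)-4-[(2-oxo-2H-pyran-3-yl)oxy]phenyl]ethyl]phenoxy]-4-methoxybenzaldehyde | COc1ccc(C=O)cc1Oc1ccc(CCc2ccc(OC3=CC=COC3=O)c(OCc3ccccc3)c2)cc1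
F9 | step 5 | (2E)-3-[3-[4-[2-[3-(benzyloxy)-4-[(2-oxo-2H-pyran-3-yl)oxy]phenyl]ethyl]phenoxy]-4-methoxyphenyl]prop-2-enal | COc1ccc(/C=C/C=O)cc1Oc1ccc(CCc2ccc(OC3=CC=COC3=O)c(OCc3ccccc3)c2)cc1
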